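## Plan

- **Cuts.** The three CH2OH groups go back to esters and the phenol to a pivalate, so that one hydride step ends the route. In each 2-aryl-2,3-dihydrobenzofuran the C3–C3a bond is then traced back to the C4–C4a bond of a 2-arylchroman-4-one. Each C2–aryl bond is cut to chromone + arylboronic acid, and finally the aryl–CH2 bond of the propyl chain.
- **Enabling feature.** In the dihydrofuran ring (O1, C2, C3, C3a, C7a), C2 carries the aryl group and C3 is bonded both to arene carbon C3a and to an exocyclic one-carbon group. That is a chroman-4-one whose carbonyl carbon C4 has been pushed out of the ring by a 1,2-shift of C4a from C4 to C3.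
- **Forward order.** All three benzene rings are bought. Bromochromone 4 is made once and used twice (directly for unit A, after a B-alkyl Suzuki coupling for unit B). Unit A: aryl addition to the pyranone, contraction to dihydrofuran A, borylation. Union: second aryl addition to chromone 7. Dihydrofuran B is closed last by contraction of that pyranone, followed by global reduction.
- **Stereochemistry.** C2 of each unit (R) comes from ligand-controlled Pd-catalysed conjugate addition. C3 of each unit comes from the ring contraction, which is stereospecific (iodine anti to the C2 aryl, aryl shift with inversion) and gives the trans ester without touching C2.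

Key step: step 9

Assumption: Pd/(S)-t-BuPyOx is taken to add the aryl group to the chromone face that gives the (2R)-chromanone, the sense it shows with cyclic enones; if the sense is opposite, the (R)-ligand is used in steps 5 and 8.

## Route

Step 1
Reactants: 1 1-(2-hydroxy-3-methoxyphenyl)ethan-1-one
Product: 2 1-(5-bromo-2-hydroxy-3-methoxyphenyl)ethan-1-one
Conditions: NBS, MeCN, 0 °C to rt
Reagents that add atoms: N-bromosuccinimide, O=C1CCC(=O)N1Br
Why: Electrophilic aromatic bromination, directed by the phenol OH to its only free para position (both ortho positions are substituted).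

Step 2
Reactants: 2 1-(5-bromo-2-hydroxy-3-methoxyphenyl)ethan-1-one
Product: 4 6-bromo-8-methoxy-4H-chromen-4-one, via enaminone 3 (not isolated)
Conditions: Me2NCH(OMe)2, toluene, 100 °C; then conc. HCl, CH2Cl2, reflux
Reagents that add atoms: N,N-dimethylformamide dimethyl acetal, COC(OC)N(C)C
Why: Enaminone chromone synthesis: condensation of the methyl ketone with DMF-DMA, then acid-promoted attack of the phenol on the enaminone β-carbon with loss of dimethylamine.

Step 3
Reactants: 4 6-bromo-8-methoxy-4H-chromen-4-one; 5 allyl pivalate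
Product: 7 3-(8-methoxy-4-oxo-4H-chromen-6-yl)propyl pivalate, via alkylborane 6 (not isolated)
Conditions: 5, 9-BBN-H, THF, 0 °C to rt; then 4, Pd(dppf)Cl2, AsPh3, Cs2CO3, DMF/THF/H2O, rt
Reagents that add atoms: 9-borabicyclo[3.3.1]nonane, [H]B1C2CCCC1CCC2 (kept in 6 only; it leaves only hydrogen in 7)
Why: Anti-Markovnikov hydroboration of the allyl ester followed by B-alkyl Suzuki–Miyaura coupling with the aryl bromide; carbonate at room temperature should leave the γ-pyrone intact.

Step 4
Reactants: 8 (4-hydroxy-3-methoxyphenyl)boronic acid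
Product: 9 [3-methoxy-4-(pivaloyloxy)phenyl]boronic acid
Conditions: PivCl, pyridine, CH2Cl2, 0 °C to rt; aqueous NH4Cl work-up
Reagents that add atoms: pivaloyl chloride, CC(C)(C)C(Cl)=O
Why: O-acylation of the phenol (any boron-bound acyl group hydrolyses on work-up); the pivalate resists acid, Pd and weak base, makes the ring less oxidisable, and falls to hydride at the end.

Step 5
Reactants: 4 6-bromo-8-methoxy-4H-chromen-4-one; 9 [3-methoxy-4-(pivaloyloxy)phenyl]boronic acid
Product: 10 (2R)-6-bromo-8-methoxy-2-[3-methoxy-4-(pivaloyloxy)phenyl]chroman-4-one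
Conditions: Pd(OCOCF3)2 (cat.), (S)-t-BuPyOx (cat.), NH4PF6, H2O, ClCH2CH2Cl, 60 °C
Reagents that add atoms: none
Why: Pd(II)-catalysed asymmetric conjugate addition of an arylboronic acid to a chromone (aryl–Pd insertion across C2=C3, protonolysis of the Pd enolate); the ligand selects the face and sets C2 as R, and because the cycle stays at Pd(II) the aryl bromide should be untouched.

Step 6
Reactants: 10 (2R)-6-bromo-8-methoxy-2-[3-methoxy-4-(pivaloyloxy)phenyl]chroman-4-one
Product: 12 methyl (2R,3R)-5-bromo-7-methoxy-2-[3-methoxy-4-(pivaloyloxy)phenyl]-2,3-dihydrobenzofuran-3-carboxylate, via methyl enol ether 11 (not isolated)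
Conditions: PhI(OAc)2, HC(OMe)3, conc. H2SO4 (cat.), rt
Reagents that add atoms: trimethyl orthoformate, COC(OC)OC
Why: Hypervalent-iodine oxidative ring contraction of a flavanone: iodination of enol ether 11 at C3 anti to the C2 aryl, then 1,2-shift of C4a from C4 to C3 with loss of PhI and inversion at C3, gives the trans ester with C2 untouched.

Step 7
Reactants: 12 methyl (2R,3R)-5-bromo-7-methoxy-2-[3-methoxy-4-(pivaloyloxy)phenyl]-2,3-dihydrobenzofuran-3-carboxylate
Product: 13 [(2R,3R)-7-methoxy-3-(methoxycarbonyl)-2-[3-methoxy-4-(pivaloyloxy)phenyl]-2,3-dihydrobenzofuran-5-yl]boronic acid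
Conditions: B2(OH)4, XPhos Pd G2 (cat.), XPhos, KOAc, MeOH, 60 °C
Reagents that add atoms: tetrahydroxydiboron, OB(O)B(O)O
Why: Pd-catalysed Miyaura-type borylation with tetrahydroxydiboron gives the boronic acid directly; acetate is too weak a base to epimerise C3 or cleave the pivalate, and methanol makes any exchange at the methyl ester degenerate.

Step 8
Reactants: 7 3-(8-methoxy-4-oxo-4H-chromen-6-yl)propyl pivalate; 13 [(2R,3R)-7-methoxy-3-(methoxycarbonyl)-2-[3-methoxy-4-(pivaloyloxy)phenyl]-2,3-dihydrobenzofuran-5-yl]boronic acid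
Product: 14 methyl (2R,3R)-7-methoxy-5-[(2R)-8-methoxy-4-oxo-6-[3-(pivaloyloxy)propyl]chroman-2-yl]-2-[3-methoxy-4-(pivaloyloxy)phenyl]-2,3-dihydrobenzofuran-3-carboxylate
Conditions: Pd(OCOCF3)2 (cat.), (S)-t-BuPyOx (cat.), NH4PF6, H2O, ClCH2CH2Cl, 60 °C
Reagents that add atoms: none
Why: The same Pd(II)/PyOx asymmetric conjugate addition joins the two halves; the ligand sets the new chromanone C2 as R, since the stereocentres of 13 are too remote to interfere, and any minor stereoisomer becomes a separable diastereomer.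

Step 9
Reactants: 14 methyl (2R,3R)-7-methoxy-5-[(2R)-8-methoxy-4-oxo-6-[3-(pivaloyloxy)propyl]chroman-2-yl]-2-[3-methoxy-4-(pivaloyloxy)phenyl]-2,3-dihydrobenzofuran-3-carboxylate
Product: 16 methyl (2R,3R)-7-methoxy-2-[(2R,3R)-7-methoxy-3-(methoxycarbonyl)-2-[3-methoxy-4-(pivaloyloxy)phenyl]-2,3-dihydrobenzofuran-5-yl]-5-[3-(pivaloyloxy)propyl]-2,3-dihydrobenzofuran-3-carboxylate, via methyl enol ether 15 (not isolated)
Conditions: PhI(OAc)2, HC(OMe)3, conc. H2SO4 (cat.), rt
Reagents that add atoms: trimethyl orthoformate, COC(OC)OC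
Why: Acid and orthoformate turn the C4 ketone into enol ether 15; PhI(OAc)2 attacks C3 anti to the C2 aryl to give a C3–iodine(III) species with C4 as a dimethoxy-substituted cationic centre, and arene carbon C4a then shifts from C4 to C3 with loss of PhI, the resulting dimethoxycarbenium ion collapsing to the methyl ester. The closest known reaction type is the iodine(III)- or thallium(III)-mediated oxidative rearrangement of flavanones to methyl trans-2-aryl-2,3-dihydrobenzofuran-3-carboxylates. The dihydrofuran ring arises by 6-to-5 contraction of the pyranone: the new C3–C3a bond forms through an aryl-bridged (phenonium-like, three-membered) transition state, and C4 leaves the ring to become the ester carbon. The new stereocentre C3 is controlled by C2, because iodine enters trans to the equatorial aryl and the shift inverts C3, so the ester ends trans to the aryl while C2 itself is not involved and stays R. The step needs ring contraction to win over the 1,2-shift of the C2 aryl (isoflavone), over dehydrogenation (flavone) and over oxidation of the electron-rich rings. The equatorial C3–I bond is antiperiplanar to C4–C4a and not to C2–aryl, the migrating ring carries an ortho oxygen that raises its migratory aptitude, and the phenol and all hydroxyl groups are masked as esters so that no easily oxidised OH is exposed.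

Step 10
Reactants: 16 methyl (2R,3R)-7-methoxy-2-[(2R,3R)-7-methoxy-3-(methoxycarbonyl)-2-[3-methoxy-4-(pivaloyloxy)phenyl]-2,3-dihydrobenzofuran-5-yl]-5-[3-(pivaloyloxy)propyl]-2,3-dihydrobenzofuran-3-carboxylate
Product: 17 4-[(2R,3S)-3-(hydroxymethyl)-5-[(2R,3S)-3-(hydroxymethyl)-5-(3-hydroxypropyl)-7-methoxy-2,3-dihydrobenzofuran-2-yl]-7-methoxy-2,3-dihydrobenzofuran-2-yl]-2-methoxyphenol
Conditions: LiAlH4 (excess), THF, 0 °C to rt; aqueous Rochelle salt, then NH4Cl
Reagents that add atoms: none
Why: Hydride reduction converts both methyl esters into CH2OH and cleaves the alkyl and the aryl pivalate in one operation; ester reduction at 0 °C should outrun enolisation, so C3 of each unit keeps its configuration (the label changes from R to S only because CH2OH ranks below C2).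

## Compound list

1 | 1-(2-hydroxy-3-methoxyphenyl)ethan-1-one | CC(=O)c1cccc(OC)c1O | starting material
2 | 1-(5-bromo-2-hydroxy-3-methoxyphenyl)ethan-1-one | CC(=O)c1cc(Br)cc(OC)c1O | intermediate
3 | (E)-1-(5-bromo-2-hydroxy-3-methoxyphenyl)-3-(dimethylamino)prop-2-en-1-one | CN(C)/C=C/C(=O)c1cc(Br)cc(OC)c1O | intermediate (not isolated)
4 | 6-bromo-8-methoxy-4H-chromen-4-one | COc1cc(Br)cc2c(=O)ccoc12 | intermediate
5 | allyl pivalate (prop-2-en-1-yl 2,2-dimethylpropanoate) | C=CCOC(=O)C(C)(C)C | starting material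
6 | 3-(9-borabicyclo[3.3.1]nonan-9-yl)propyl pivalate | CC(C)(C)C(=O)OCCCB1C2CCCC1CCC2 | intermediate (not isolated)
7 | 3-(8-methoxy-4-oxo-4H-chromen-6-yl)propyl pivalate | COc1cc(CCCOC(=O)C(C)(C)C)cc2c(=O)ccoc12 | intermediate
8 | (4-hydroxy-3-methoxyphenyl)boronic acid | COc1cc(B(O)O)ccc1O | starting material
9 | [3-methoxy-4-(pivaloyloxy)phenyl]boronic acid | COc1cc(B(O)O)ccc1OC(=O)C(C)(C)C | intermediate
10 | (2R)-6-bromo-8-methoxy-2-[3-methoxy-4-(pivaloyloxy)phenyl]chroman-4-one | COc1cc([C@H]2CC(=O)c3cc(Br)cc(OC)c3O2)ccc1OC(=O)C(C)(C)C | intermediate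
11 | (2R)-6-bromo-4,8-dimethoxy-2-[3-methoxy-4-(pivaloyloxy)phenyl]-2H-chromene | COc1cc([C@H]2C=C(OC)c3cc(Br)cc(OC)c3O2)ccc1OC(=O)C(C)(C)C | intermediate (not isolated)
12 | methyl (2R,3R)-5-bromo-7-methoxy-2-[3-methoxy-4-(pivaloyloxy)phenyl]-2,3-dihydrobenzofuran-3-carboxylate | COc1cc([C@@H]2Oc3c(OC)cc(Br)cc3[C@H]2C(=O)OC)ccc1OC(=O)C(C)(C)C | intermediate
13 | [(2R,3R)-7-methoxy-3-(methoxycarbonyl)-2-[3-methoxy-4-(pivaloyloxy)phenyl]-2,3-dihydrobenzofuran-5-yl]boronic acid | COc1cc([C@@H]2Oc3c(OC)cc(B(O)O)cc3[C@H]2C(=O)OC)ccc1OC(=O)C(C)(C)C | intermediate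
14 | methyl (2R,3R)-7-methoxy-5-[(2R)-8-methoxy-4-oxo-6-[3-(pivaloyloxy)propyl]chroman-2-yl]-2-[3-methoxy-4-(pivaloyloxy)phenyl]-2,3-dihydrobenzofuran-3-carboxylate | COc1cc([C@@H]2Oc3c(OC)cc([C@H]4CC(=O)c5cc(CCCOC(=O)C(C)(C)C)cc(OC)c5O4)cc3[C@H]2C(=O)OC)ccc1OC(=O)C(C)(C)C | intermediate
15 | methyl (2R,3R)-5-[(2R)-4,8-dimethoxy-6-[3-(pivaloyloxy)propyl]-2H-chromen-2-yl]-7-methoxy-2-[3-methoxy-4-(pivaloyloxy)phenyl]-2,3-dihydrobenzofuran-3-carboxylate | COc1cc([C@@H]2Oc3c(OC)cc([C@H]4C=C(OC)c5cc(CCCOC(=O)C(C)(C)C)cc(OC)c5O4)cc3[C@H]2C(=O)OC)ccc1OC(=O)C(C)(C)C | intermediate (not isolated)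
16 | methyl (2R,3R)-7-methoxy-2-[(2R,3R)-7-methoxy-3-(methoxycarbonyl)-2-[3-methoxy-4-(pivaloyloxy)phenyl]-2,3-dihydrobenzofuran-5-yl]-5-[3-(pivaloyloxy)propyl]-2,3-dihydrobenzofuran-3-carboxylate | COc1cc([C@@H]2Oc3c(OC)cc([C@@H]4Oc5c(OC)cc(CCCOC(=O)C(C)(C)C)cc5[C@H]4C(=O)OC)cc3[C@H]2C(=O)OC)ccc1OC(=O)C(C)(C)C | intermediate
17 | 4-[(2R,3S)-3-(hydroxymethyl)-5-[(2R,3S)-3-(hydroxymethyl)-5-(3-hydroxypropyl)-7-methoxy-2,3-dihydrobenzofuran-2-yl]-7-methoxy-2,3-dihydrobenzofuran-2-yl]-2-methoxyphenol (CNP0599161.1) | COc1cc([C@@H]2Oc3c(OC)cc([C@@H]4Oc5c(OC)cc(CCCO)cc5[C@H]4CO)cc3[C@H]2CO)ccc1O | target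

## Summary and risks

Total step count: 10. Longest linear sequence: 8 steps (1 to 17 through steps 1, 2, 5, 6, 7, 8, 9, 10).

**Steps most likely to fail**

**Step 9.** The iodine(III) oxidant may attack the electron-rich diaryl ether rings, the electron-rich C2 aryl may migrate instead of C4a (isoflavone pathway) or the ring may simply be dehydrogenated, and acid may open the benzylic C2–O bond with loss of configuration. The fallback is a non-oxidative ring contraction by Wolff rearrangement. It sets out from 14: condensation with DMF-DMA (toluene, 90 °C) at the C3 methylene should give the 3-(dimethylaminomethylidene)chromanone F1. Diazo transfer to this enaminone with tosyl azide (CH2Cl2, rt) should give the 3-diazochromanone F2. Irradiation (365 nm, MeOH, rt) should trigger the Wolff rearrangement, and methanol should trap the ring-contracted ketene as 16 together with its ring-B C3 epimer, the cis ester F3. DBU (CH2Cl2, rt) should equilibrate F3 to the trans ester. The fallback comes back to the route at 16.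

**Step 8.** Transmetalation and insertion with the bulky chiral catalyst and the elaborate boronic acid may be slow, so that protodeboronation competes and face selection at the new C2 is incomplete. The fallback gives up stereocontrol in the C–C bond formation and recovers it by a catalyst-controlled reduction. It sets out from 7 and 13: the more active achiral catalyst Pd(OCOCF3)2/2,2'-bipyridine (aqueous DCE, 60 °C) should give 14 together with its chromanone C2 epimer F4. Asymmetric transfer hydrogenation in kinetic-resolution mode (Cp*RhCl[(S,S)-TsDPEN], HCO2H/Et3N, EtOAc, rt, stopped near half conversion) should reduce the (2S)-configured F4 in the matched sense to the cis chroman-4-ol F5. The (2R)-ketone should remain and be separated from the alcohol by chromatography. The fallback comes back to the route at 14.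

**Step 3.** Aqueous base may open the γ-pyrone ring, and the alkylborane may undergo protodeboronation or β-hydride elimination before it couples. The fallback couples before the pyrone is built. It sets out from 2 and 6: B-alkyl Suzuki–Miyaura coupling (Pd(OAc)2, SPhos, Cs2CO3, THF/H2O, 50 °C) should give 3-(3-acetyl-4-hydroxy-5-methoxyphenyl)propyl pivalate F6. DMF-DMA (toluene, 100 °C) should give the enaminone F7, which conc. HCl (CH2Cl2, reflux) should cyclise. The fallback comes back to the route at 7.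

## Further compounds

F1 | step 9 | methyl (2R,3R)-5-[(2S,3E)-3-(dimethylaminomethylidene)-8-methoxy-4-oxo-6-[3-(pivaloyloxy)propyl]chroman-2-yl]-7-methoxy-2-[3-methoxy-4-(pivaloyloxy)phenyl]-2,3-dihydrobenzofuran-3-carboxylate (C2 unchanged in space; the label becomes S) | COc1cc([C@@H]2Oc3c(OC)cc([C@H]4/C(=C\N(C)C)C(=O)c5cc(CCCOC(=O)C(C)(C)C)cc(OC)c5O4)cc3[C@H]2C(=O)OC)ccc1OC(=O)C(C)(C)C
F2 | step 9 | methyl (2R,3R)-5-[(2S)-3-diazo-8-methoxy-4-oxo-6-[3-(pivaloyloxy)propyl]chroman-2-yl]-7-methoxy-2-[3-methoxy-4-(pivaloyloxy)phenyl]-2,3-dihydrobenzofuran-3-carboxylate (C2 unchanged in space; the label becomes S) | COc1cc([C@@H]2Oc3c(OC)cc([C@H]4C(=[N+]=[N-])C(=O)c5cc(CCCOC(=O)C(C)(C)C)cc(OC)c5O4)cc3[C@H]2C(=O)OC)ccc1OC(=O)C(C)(C)C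
F3 | step 9 | methyl (2R,3S)-7-methoxy-2-[(2R,3R)-7-methoxy-3-(methoxycarbonyl)-2-[3-methoxy-4-(pivaloyloxy)phenyl]-2,3-dihydrobenzofuran-5-yl]-5-[3-(pivaloyloxy)propyl]-2,3-dihydrobenzofuran-3-carboxylate (cis in ring B) | COc1cc([C@@H]2Oc3c(OC)cc([C@@H]4Oc5c(OC)cc(CCCOC(=O)C(C)(C)C)cc5[C@@H]4C(=O)OC)cc3[C@H]2C(=O)OC)ccc1OC(=O)C(C)(C)C
F4 | step 8 | methyl (2R,3R)-7-methoxy-5-[(2S)-8-methoxy-4-oxo-6-[3-(pivaloyloxy)propyl]chroman-2-yl]-2-[3-methoxy-4-(pivaloyloxy)phenyl]-2,3-dihydrobenzofuran-3-carboxylate | COc1cc([C@@H]2Oc3c(OC)cc([C@@H]4CC(=O)c5cc(CCCOC(=O)C(C)(C)C)cc(OC)c5O4)cc3[C@H]2C(=O)OC)ccc1OC(=O)C(C)(C)C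
F5 | step 8 | methyl (2R,3R)-5-[(2S,4S)-4-hydroxy-8-methoxy-6-[3-(pivaloyloxy)propyl]chroman-2-yl]-7-methoxy-2-[3-methoxy-4-(pivaloyloxy)phenyl]-2,3-dihydrobenzofuran-3-carboxylate | COc1cc([C@@H]2Oc3c(OC)cc([C@@H]4C[C@H](O)c5cc(CCCOC(=O)C(C)(C)C)cc(OC)c5O4)cc3[C@H]2C(=O)OC)ccc1OC(=O)C(C)(C)C
F6 | step 3 | 3-(3-acetyl-4-hydroxy-5-methoxyphenyl)propyl pivalate | CC(=O)c1cc(CCCOC(=O)C(C)(C)C)cc(OC)c1O
F7 | step 3 | (E)-3-[3-[3-(dimethylamino)prop-2-enoyl]-4-hydroxy-5-methoxyphenyl]propyl pivalate | CN(C)/C=C/C(=O)c1cc(CCCOC(=O)C(C)(C)C)cc(OC)c1O
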